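Ring atoms: C1 (CH2OH), C2 (C=O), C3 (OTig), C4 (iPr), C5 (OAng), C6 (=CH). Everything rests on reading the enone O=C2–C1=C6 as the formal metathesis product of a terminal alkyne (C1≡C2) and an aldehyde (C6). One gold/acid operation hydrates the alkyne at C2, steered by the neighbouring C3 tiglate carbonyl, and condenses the nascent methyl ketone onto C6. This closes the only ring without touching C3–C5. The precursor is a linear silyl-capped 5-alkynal already carrying both esters. Its stereotriad comes from an Evans syn aldol and an Evans–Tishchenko reduction that sets C5 while delivering the tiglate to O3. Baylis–Hillman hydroxymethylation of C1 finishes.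

Key step: step 7

Remark on the chemistry: 1 is taken as a commercial compound (otherwise one N-acylation of (R)-4-benzyloxazolidin-2-one with isovaleryl chloride). The ring numbers C1–C7 of the target are also used for the acyclic intermediates. Angeloyl = (Z)-2-methylbut-2-enoyl and tigloyl = (E)-2-methylbut-2-enoyl.

Step 1
Reactants: 1 (R)-4-benzyl-3-(3-methylbutanoyl)oxazolidin-2-one; 2 3-(trimethylsilyl)prop-2-ynal
Product: 5 (R)-4-benzyl-3-[(2R,3R)-3-hydroxy-2-isopropyl-5-(trimethylsilyl)pent-4-ynoyl]oxazolidin-2-one, via boron enolate 3 (not isolated), via boron aldolate 4 (not isolated)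
Conditions: Bu2BOTf, Et3N, CH2Cl2, 0 °C; 2, −78 → 0 °C; H2O2, MeOH, pH 7 buffer
Reagents that add atoms: none
Why: Evans syn aldol, in which the Z-boron enolate 3 reacts through a Zimmerman–Traxler chair whose one face is shielded by the (R)-benzyl auxiliary, so that C4 and C3 should be set together as the syn (2R,3R) pair.

Step 2
Reactants: 5 syn-aldol imide; 6 N,O-dimethylhydroxylamine hydrochloride
Product: 7 (2R,3R)-3-hydroxy-N-methoxy-N-methyl-2-isopropyl-5-(trimethylsilyl)pent-4-ynamide
Conditions: 6, AlMe3, CH2Cl2, −15 °C → rt; cold 0.5 M HCl work-up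
Reagents that add atoms: N,O-dimethylhydroxylamine hydrochloride (6), CNOC.Cl
Why: Weinreb transamidation, in which the aluminium amide is guided by the free β-hydroxy group to the exocyclic imide carbonyl, releases the auxiliary and touches no stereocentre.

Step 3
Reactants: 7 Weinreb amide; 8 2-methylprop-1-enylmagnesium bromide
Product: 9 (5R,6R)-6-hydroxy-2-methyl-5-isopropyl-8-(trimethylsilyl)oct-2-en-7-yn-4-one
Conditions: 8 (3.5 equiv), THF, −20 → 0 °C; inverse quench into cold 1 M HCl
Reagents that add atoms: 2-methylprop-1-enylmagnesium bromide (8), CC(C)=C[Mg]Br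
Why: Weinreb ketone synthesis, in which the magnesium-chelated tetrahedral adduct survives until the acidic quench, so that only one alkenyl group is delivered and the β,β-disubstituted enone resists conjugate addition.

Step 4
Reactants: 9 β-hydroxy enone; 10 (E)-2-methylbut-2-enal (tiglaldehyde)
Product: 12 (3R,4S,5S)-5-hydroxy-7-methyl-4-isopropyl-1-(trimethylsilyl)oct-6-en-1-yn-3-yl (E)-2-methylbut-2-enoate, via samarium hemiacetal 11 (not isolated)
Conditions: 10 (6 equiv), SmI2 (0.3 equiv), THF, −10 °C
Reagents that add atoms: (E)-2-methylbut-2-enal (10), C/C=C(\C)C=O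
Why: Evans–Tishchenko reduction, in which the hemiacetal 11 bound to trivalent samarium passes its hydride intramolecularly through a chair-like transition state to the C5 ketone, which should set C5 1,3-anti to O3 and leave the oxidised aldehyde as the tiglate on O3, so that the two oxygens are told apart without protecting groups.

Step 5
Reactants: 12 hydroxy tiglate; 13 angelic acid
Product: 15 (3R,4S,5S)-5-angeloyloxy-7-methyl-4-isopropyl-1-(trimethylsilyl)oct-6-en-1-yn-3-yl (E)-2-methylbut-2-enoate, via mixed anhydride 14 (not isolated)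
Conditions: 13, 2,4,6-Cl3C6H2COCl, Et3N, toluene, rt; then 12, 75 °C
Reagents that add atoms: angelic acid (13), C/C=C(/C)C(=O)O
Why: Yamaguchi-type mixed-anhydride esterification run without DMAP, which acylates the free C5 allylic alcohol with retention at C5 and is the established way to transfer an angeloyl group without Z-to-E isomerisation.

Step 6
Reactants: 15 diester enyne
Product: 17 (2R,3R,4R)-2-angeloyloxy-3-isopropyl-4-tigloyloxy-6-(trimethylsilyl)hex-5-ynal, via secondary ozonide 16 (not isolated)
Conditions: O3, CH2Cl2, −78 °C, Sudan Red 7B as end-point indicator; Me2S, −78 °C → rt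
Reagents that add atoms: ozone, [O-][O+]=O
Why: Ozonolysis with reductive work-up, in which the electron-rich trisubstituted C6=CMe2 olefin should react far faster than the two ester-conjugated olefins and the silylalkyne, so that one equivalent of ozone unmasks the C6 aldehyde without touching C5.

Step 7
Reactants: 17 silyl-capped alkynal
Product: 21 (4S,5S,6R)-4-angeloyloxy-5-isopropyl-6-tigloyloxycyclohex-2-en-1-one, via terminal alkynal 18 (not isolated), via keto aldehyde 19 (not isolated), via aldol 20 (not isolated)
Conditions: AgOTf (10 mol %), 1,4-dioxane/H2O 10:1, rt; Ph3PAuNTf2 (5 mol %), 40 °C; TsOH·H2O (20 mol %), 60 °C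
Reagents that add atoms: water, O
Why: Silver-catalysed protodesilylation bares the terminal alkyne 18, whose π-complex with monovalent gold is attacked at the internal carbon C2 by the C3 tiglate carbonyl oxygen (5-exo-dig), and water opens the dioxolenium so that protodeauration leaves methyl ketone 19 with the C3–O bond never broken. TsOH then enolises towards C1, the enol adds to the C6 aldehyde, and aldol 20 loses water to give the conjugated C1=C6 enone. The closest known reaction type is the hydrative carbocyclisation of terminal 5-alkynals to cyclohex-2-enones, that is neighbouring-group-assisted gold hydration of a propargylic ester followed by intramolecular aldol condensation. The single ring closes in the 6-(enolendo)-exo-trig mode by forming the C1–C6 bond. No new stereocentre survives because the transient C6 carbinol is dehydrated, C4 and C5 are carried through, and C3 is self-correcting because its equatorial ester trans to the isopropyl group is the more stable epimer of the α-acyloxy ketone. The step needs Markovnikov hydration at C2, secured by the terminal alkyne and the ester participation, and productive enolisation only towards C1, secured because a C3 or C5 enol could close only a four-membered ring, while amine-free acid catalysis limits epimerisation at C5.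

Step 8
Reactants: 21 cyclohexenone; 22 formaldehyde
Product: 23 (4S,5S,6R)-4-angeloyloxy-2-(hydroxymethyl)-5-isopropyl-6-tigloyloxycyclohex-2-en-1-one (target)
Conditions: 37% aq. HCHO, DMAP (0.3 equiv), THF, rt
Reagents that add atoms: formaldehyde (22), C=O
Why: Morita–Baylis–Hillman reaction, in which DMAP adds reversibly to C6, the resulting enolate attacks formaldehyde at C1 and loss of DMAP restores the enone, no stereocentre being formed or touched.

Compound list
1 | (R)-4-benzyl-3-(3-methylbutanoyl)oxazolidin-2-one | CC(C)CC(=O)N1[C@H](Cc2ccccc2)COC1=O | starting material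
2 | 3-(trimethylsilyl)prop-2-ynal | C[Si](C)(C)C#CC=O | starting material
3 | (Z)-dibutylboron enolate of 1 | CC(C)/C=C(\OB(CCCC)CCCC)N1[C@H](Cc2ccccc2)COC1=O | intermediate
4 | dibutylboron aldolate of 5 | O=C(N1[C@H](Cc2ccccc2)COC1=O)[C@H](C(C)C)[C@@H](OB(CCCC)CCCC)C#C[Si](C)(C)C | intermediate
5 | (R)-4-benzyl-3-[(2R,3R)-3-hydroxy-2-isopropyl-5-(trimethylsilyl)pent-4-ynoyl]oxazolidin-2-one | O=C(N1[C@H](Cc2ccccc2)COC1=O)[C@H](C(C)C)[C@@H](O)C#C[Si](C)(C)C | intermediate
6 | N,O-dimethylhydroxylamine hydrochloride | CNOC.Cl | starting material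
7 | (2R,3R)-3-hydroxy-N-methoxy-N-methyl-2-isopropyl-5-(trimethylsilyl)pent-4-ynamide | CON(C)C(=O)[C@H](C(C)C)[C@@H](O)C#C[Si](C)(C)C | intermediate
8 | 2-methylprop-1-enylmagnesium bromide | CC(C)=C[Mg]Br | starting material
9 | (5R,6R)-6-hydroxy-2-methyl-5-isopropyl-8-(trimethylsilyl)oct-2-en-7-yn-4-one | CC(C)=CC(=O)[C@H](C(C)C)[C@@H](O)C#C[Si](C)(C)C | intermediate
10 | (E)-2-methylbut-2-enal (tiglaldehyde) | C/C=C(\C)C=O | starting material
11 | O3 hemiacetal of 9 with 10, samarium-bound in the flask, drawn as the free hemiacetal (hemiacetal carbon undefined) | CC(C)=CC(=O)[C@H](C(C)C)[C@@H](OC(O)/C(C)=C/C)C#C[Si](C)(C)C | intermediate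
12 | (3R,4S,5S)-5-hydroxy-7-methyl-4-isopropyl-1-(trimethylsilyl)oct-6-en-1-yn-3-yl (E)-2-methylbut-2-enoate | CC(C)=C[C@H](O)[C@H](C(C)C)[C@@H](OC(=O)/C(C)=C/C)C#C[Si](C)(C)C | intermediate
13 | angelic acid, (Z)-2-methylbut-2-enoic acid | C/C=C(/C)C(=O)O | starting material
14 | (Z)-2-methylbut-2-enoic 2,4,6-trichlorobenzoic anhydride | C/C=C(/C)C(=O)OC(=O)c1c(Cl)cc(Cl)cc1Cl | intermediate
15 | (3R,4S,5S)-5-angeloyloxy-7-methyl-4-isopropyl-1-(trimethylsilyl)oct-6-en-1-yn-3-yl (E)-2-methylbut-2-enoate | CC(C)=C[C@H](OC(=O)/C(C)=C\C)[C@H](C(C)C)[C@@H](OC(=O)/C(C)=C/C)C#C[Si](C)(C)C | intermediate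
16 | secondary ozonide of 15 (3,3-dimethyl-1,2,4-trioxolan-5-yl group on C5, trioxolane CH undefined) | CC1(C)OOC(O1)[C@H](OC(=O)/C(C)=C\C)[C@H](C(C)C)[C@@H](OC(=O)/C(C)=C/C)C#C[Si](C)(C)C | intermediate
17 | (2R,3R,4R)-2-angeloyloxy-3-isopropyl-4-tigloyloxy-6-(trimethylsilyl)hex-5-ynal | O=C[C@H](OC(=O)/C(C)=C\C)[C@H](C(C)C)[C@@H](OC(=O)/C(C)=C/C)C#C[Si](C)(C)C | intermediate
18 | (2R,3R,4R)-2-angeloyloxy-3-isopropyl-4-tigloyloxyhex-5-ynal | O=C[C@H](OC(=O)/C(C)=C\C)[C@H](C(C)C)[C@@H](OC(=O)/C(C)=C/C)C#C | intermediate
19 | (2R,3S,4R)-2-angeloyloxy-3-isopropyl-5-oxo-4-tigloyloxyhexanal | O=C[C@H](OC(=O)/C(C)=C\C)[C@H](C(C)C)[C@@H](OC(=O)/C(C)=C/C)C(C)=O | intermediate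
20 | 4-angeloyloxy-3-hydroxy-5-isopropyl-6-tigloyloxycyclohexanone (carbinol C3 as both epimers, other centres as in 21) | C/C=C(/C)C(=O)O[C@H]1C(O)CC(=O)[C@H](OC(=O)/C(C)=C/C)[C@H]1C(C)C | intermediate
21 | (4S,5S,6R)-4-angeloyloxy-5-isopropyl-6-tigloyloxycyclohex-2-en-1-one | C/C=C(/C)C(=O)O[C@H]1C=CC(=O)[C@H](OC(=O)/C(C)=C/C)[C@H]1C(C)C | intermediate
22 | formaldehyde | C=O | starting material
23 | (4S,5S,6R)-4-angeloyloxy-2-(hydroxymethyl)-5-isopropyl-6-tigloyloxycyclohex-2-en-1-one | C/C=C(/C)C(=O)O[C@H]1C=C(CO)C(=O)[C@H](OC(=O)/C(C)=C/C)[C@H]1C(C)C | target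

Total step count: 8. Longest linear sequence: 8 steps (1 → 23).

Steps most likely to fail

Step 7 (key step): acid-induced epimerisation of the α-acyloxy aldehyde at C5, or loss of both acids with aromatisation, may outrun the aldol condensation. The fallback replaces carbonyl condensation by olefin metathesis and sets out from 15. The same silver/gold hydration (AgOTf, then Ph3PAuNTf2, wet 1,4-dioxane, 40 °C) should give methyl ketone F1. Mannich-type α-methylenation (paraformaldehyde, iPr2NH·CF3CO2H, THF, reflux) should give vinyl ketone F2. Ring-closing metathesis (second-generation Hoveyda–Grubbs catalyst, toluene, 80 °C) should then join C1 and C6 with loss of 2-methylpropene, and the fallback comes back to the route at 21.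

Step 8: slow conjugate addition of DMAP at the hindered C6, or acyl transfer to the nucleophilic catalyst and to the new primary alcohol, may erode the reaction. The fallback uses cross-coupling and sets out from 21. α-Iodination (I2, pyridine, CH2Cl2, rt) should give 2-iodoenone F3. Stille coupling with Bu3SnCH2OH (Pd2(dba)3, AsPh3, CuI, NMP, 50 °C) should come back to the route at 23.

Step 4: four processes may spoil the reduction. These are sluggish hemiacetal formation with the conjugated aldehyde, the axial isopropyl group in the hydride-transfer chair, retro-aldol cleavage, and later O3-to-O5 acyl migration. The fallback separates reduction from acylation and sets out from 9. Hydroxy-directed Saksena–Evans reduction (Me4NBH(OAc)3, MeCN/AcOH, −30 °C) should give 1,3-anti diol F4. Selective acylation of the less hindered propargylic O3 (tigloyl chloride, 2,4,6-collidine, CH2Cl2, −40 °C) should come back to the route at 12.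

Further compounds
F1 | step 7 | methyl ketone, (3R,4S,5S)-5-angeloyloxy-7-methyl-2-oxo-4-isopropyloct-6-en-3-yl (E)-2-methylbut-2-enoate | CC(C)=C[C@H](OC(=O)/C(C)=C\C)[C@H](C(C)C)[C@@H](OC(=O)/C(C)=C/C)C(C)=O
F2 | step 7 | vinyl ketone, (4R,5S,6S)-6-angeloyloxy-8-methyl-3-oxo-5-isopropylnona-1,7-dien-4-yl (E)-2-methylbut-2-enoate | CC(C)=C[C@H](OC(=O)/C(C)=C\C)[C@H](C(C)C)[C@@H](OC(=O)/C(C)=C/C)C(=O)C=C
F3 | step 8 | 2-iodoenone, 4-angeloyloxy-2-iodo-5-isopropyl-6-tigloyloxycyclohex-2-en-1-one (stereocentres placed as in 21) | C/C=C(/C)C(=O)O[C@H]1C=C(I)C(=O)[C@H](OC(=O)/C(C)=C/C)[C@H]1C(C)C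
F4 | step 4 | 1,3-anti diol, (3R,4S,5S)-7-methyl-4-isopropyl-1-(trimethylsilyl)oct-6-en-1-yne-3,5-diol | CC(C)=C[C@H](O)[C@H](C(C)C)[C@@H](O)C#C[Si](C)(C)C
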